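**Plan**
1. Terpene ring numbering: C1 (=C–CH3), C2 (=CH), C3 (CH–Ar), C4 (CH–iPr), C5, C6. The first cut breaks the Ar–C3 bond and at the same time excises C2 (bonds C1–C2 and C2–C3). This contracts the cyclohexene to a cyclopentene and leaves magnolol, a CHCl unit and (S)-3-isopropyl-1-methylcyclopentene.
2. Enabling feature: C1=C2–C3(Ar) is an allyl triad whose central atom C2 bears only H and whose terminus C3 bears the arene, so it is a trapped cyclohexenyl cation. Such a cation is the electrocyclic valence isomer of a cyclopropyl cation, so C2 can start as the chlorine-bearing one-carbon bridge over C1–C3 of a bicyclo[3.1.0]hexane.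
3. Further cuts: the cyclopentene C1=C3 bond (carbonyl coupling) and C4–C5 (Michael addition), leading back to isovaleraldehyde and methyl vinyl ketone.
4. Forward order: chain (C4–C5), five-membered ring (C1=C3), cyclopropane (C2 added), then the six-membered ring, the alkene, the aryl bond and the C3 centre in one operation.
5. Stereochemistry: C4 comes from enamine organocatalysis. C3 comes from C4 by anti attack of the arene on the planar cation. The cyclopropane centres are transient.

Key step: step 4

Assumption: magnolol (5,5'-diallylbiphenyl-2,2'-diol) is taken as a commercial starting material.
Assumption: the (S)-diarylprolinol ether is taken to shield the enamine face as in its other aldehyde α-functionalisations, which leads to (S)-3; the (R)-catalyst is equally available should the sense be opposite.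

Step 1
Reactants: 1 isovaleraldehyde (3-methylbutanal); 2 methyl vinyl ketone (but-3-en-2-one)
Product: 3 (S)-2-isopropyl-5-oxohexanal
Conditions: (S)-2-[methoxy(diphenyl)methyl]pyrrolidine (5 mol %), ethyl 3,4-dihydroxybenzoate (20 mol %), neat, 4 °C
Reagents that add atoms: none
Why: Enamine-catalysed asymmetric Michael addition, in which the E-enamine of 1 is shielded on one face by the CPh2OMe group and adds through its open face to the catechol-activated enone 2, setting the isopropyl-bearing centre (later C4) as S.

Step 2
Reactants: 3 (S)-2-isopropyl-5-oxohexanal
Product: 4 (S)-3-isopropyl-1-methylcyclopent-1-ene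
Conditions: TiCl3(DME)1.5, Zn–Cu, DME, reflux; 3 added slowly by syringe pump; pentane work-up, careful distillation
Reagents that add atoms: none
Why: Intramolecular McMurry coupling, in which low-valent titanium joins aldehyde and ketone carbon in a favourable five-membered ring closure and deoxygenates the bound diolate to the trisubstituted alkene, so the C=C sits exactly between the former carbonyl carbons, and slow addition to excess reagent consumes the aldehyde before its α-centre can enolise.

Step 3
Reactants: 4 (S)-3-isopropyl-1-methylcyclopent-1-ene
Product: 5 (1R,4S,5S,6S)-6-chloro-4-isopropyl-1-methylbicyclo[3.1.0]hexane (chlorine endo, over the five-membered ring; cyclopropane on the face opposite to isopropyl)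
Conditions: CH2Cl2 (excess), MeLi (halide-free, slow addition), Et2O, −35 → −10 °C; cold neutral work-up, no silica, stored cold and used at once
Reagents that add atoms: dichloromethane, ClCCl
Why: Chlorocarbenoid cyclopropanation ([2+1] addition), in which the electron-rich trisubstituted alkene is the only reactive site, addition is suprafacial and should occur mainly anti to isopropyl with chlorine preferring the endo position syn to the two ring alkyl residues; the three new centres are erased in step 4, so only the endo orientation matters and the exo epimer is carried along as a spectator.

Step 4
Reactants: 5 (1R,4S,5S,6S)-6-chloro-4-isopropyl-1-methylbicyclo[3.1.0]hexane; 6 magnolol (5,5'-diallylbiphenyl-2,2'-diol)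
Product: 8 piperitylmagnolol [3-((1S,6S)-6-isopropyl-3-methylcyclohex-2-en-1-yl)-5,5'-diallylbiphenyl-2,2'-diol; target], via piperityl cation 7 (not isolated)
Conditions: AgOTf, 2,6-di-tert-butyl-4-methylpyridine, 6 in threefold excess, CH2Cl2/HFIP, −40 → 0 °C, dark
Reagents that add atoms: none
Why: Proposed new method: Ag(I) abstracts the endo chloride from C6 while the fused C1–C5 bond of 5 opens in a concerted disrotatory two-electron electrocyclic process (Woodward–Hoffmann–DePuy rule: the ring bonds cis to the leaving group turn inward), so the cyclopentane takes up the carbenoid carbon and becomes the cis-configured cyclohexenyl (piperityl) cation 7, which is attacked by the free ortho carbon of 6 (Friedel–Crafts step) and rearomatises by proton loss to the pyridine. The closest known reaction types are the silver-promoted ring expansion of 6-halobicyclo[3.1.0]hexanes with capture by oxygen, nitrogen or tethered arene nucleophiles and the acid-mediated terpenylation of resorcinols through the same type of p-menthenyl cation; new is their union with an intermolecular phenol carbon as the trap under buffered conditions. No ring is closed by bond formation: the six-membered ring arises by cleavage of the zero-atom bridge of the bicycle, a one-carbon expansion of the five-membered ring. The only new stereocentre, C3, is controlled by the untouched C4 centre, because the pseudo-equatorial isopropyl group of the half-chair cation shields one face and the arene adds anti to it to give the trans (1S,6S) product, while the cyclopropane centres vanish in the planar cation so that both facial isomers of 5 converge. The step needs endo over exo reactivity (only the endo chloride can open to a cis-allyl cation in a six-membered ring, the exo epimer stays untouched and is removed afterwards), C3 over C1 attack (secondary, less hindered terminus, product keeps the trisubstituted alkene), carbon over oxygen and arene over allyl C=C attack (HFIP hydrogen-bonds the phenol oxygen, any aryl ether should re-ionise in this medium, the para positions are blocked and only the carbon ortho to OH is activated) and mono over double alkylation (excess of the C2-symmetric 6, which is recovered). The buffer keeps strong acid out, so that neither proton shuffling through achiral α-terpinene, which would erode the C4 centre, nor addition of the phenol OH to the new alkene should set in.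

**Compound list**
1 | isovaleraldehyde (3-methylbutanal) | CC(C)CC=O | starting material
2 | methyl vinyl ketone (but-3-en-2-one) | C=CC(C)=O | starting material
3 | (S)-2-isopropyl-5-oxohexanal | CC(=O)CC[C@H](C=O)C(C)C | intermediate
4 | (S)-3-isopropyl-1-methylcyclopent-1-ene | CC1=C[C@H](C(C)C)CC1 | intermediate
5 | (1R,4S,5S,6S)-6-chloro-4-isopropyl-1-methylbicyclo[3.1.0]hexane (endo-Cl) | C[C@@]12CC[C@@H](C(C)C)[C@@H]1[C@@H]2Cl | intermediate
6 | magnolol (5,5'-diallylbiphenyl-2,2'-diol) | C=CCc1ccc(O)c(-c2cc(CC=C)ccc2O)c1 | starting material
7 | (S)-4-isopropyl-1-methylcyclohex-2-enyl (piperityl) cation, not isolated | CC1=C[CH+][C@H](C(C)C)CC1 | intermediate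
8 | piperitylmagnolol, 3-((1S,6S)-6-isopropyl-3-methylcyclohex-2-en-1-yl)-5,5'-diallylbiphenyl-2,2'-diol | C=CCc1ccc(O)c(-c2cc(CC=C)cc([C@@H]3C=C(C)CC[C@H]3C(C)C)c2O)c1 | target

**Total step count:** 4. **Longest linear sequence:** 4 (1 → 3 → 4 → 5 → 8).

**Steps most likely to fail**

1. Step 4 (labelled step).
   - Risk: capture of the cation at the phenol oxygen, or its loss of a proton, may outrun attack by the ortho carbon. A second alkylation or acid-induced ether closure may also consume product.
   - Fallback (known chemistry, sets out from 5, returns at 8): ring expansion and arylation are separated. Silver-assisted hydrolysis of 5 (AgNO3, NaHCO3, aqueous acetone, 0 °C) is the established solvolytic ring expansion of endo-6-halobicyclo[3.1.0]hexanes to cyclohex-2-enols. It should give (4S)-4-isopropyl-1-methylcyclohex-2-en-1-ol F1, and either C1 epimer serves. This alcohol is then condensed with excess 6 under the acid conditions established for the terpenylation of phenols and resorcinols with p-menth-2-en-1-ols (BF3·OEt2 on alumina or catalytic p-TsOH, CH2Cl2, 0 °C) to give 8.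

2. Step 3.
   - Risk: incomplete conversion of the valuable alkene by the short-lived carbenoid, an unfavourable endo/exo outcome, or premature ionisation of the endo chloride during isolation.
   - Fallback (sets out from 4, returns at 8): dibromocarbene (CHBr3, KOt-Bu, pentane, −20 °C) works well with the alkene as limiting reagent and always places one halogen endo. It should give (1R,4S,5S)-6,6-dibromo-4-isopropyl-1-methylbicyclo[3.1.0]hexane F2, which is kept cold. It is subjected to the silver-mediated ring expansion and arylation with 6 to give 3-((1R,6S)-2-bromo-6-isopropyl-3-methylcyclohex-2-en-1-yl)-5,5'-diallylbiphenyl-2,2'-diol F3. The vinylic bromine, a helper left by the exo halogen, is then removed by radical hydrodebromination (Bu3SnH, AIBN, benzene, 80 °C) to give 8.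

3. Step 2.
   - Risk: erosion of enantiopurity by enolisation of the α-branched aldehyde on Lewis-acidic titanium, competing intramolecular aldol condensation, or loss of the volatile hydrocarbon on isolation.
   - Fallback (sets out from 3, returns at 4): both carbonyl groups are methylenated (Ph3P=CH2 from MePPh3Br/KHMDS, THF, −78 → 0 °C) to give (S)-3-isopropyl-6-methylhepta-1,6-diene F4. The five-membered ring is then closed by ring-closing metathesis (second-generation Grubbs catalyst, CH2Cl2, 40 °C) to give 4.

**Further compounds**
F1 | step 4 | (4S)-4-isopropyl-1-methylcyclohex-2-en-1-ol (C1 epimers) | CC1(O)C=C[C@H](C(C)C)CC1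
F2 | step 3 | (1R,4S,5S)-6,6-dibromo-4-isopropyl-1-methylbicyclo[3.1.0]hexane | C[C@@]12CC[C@@H](C(C)C)[C@@H]1C2(Br)Br
F3 | step 3 | 3-((1R,6S)-2-bromo-6-isopropyl-3-methylcyclohex-2-en-1-yl)-5,5'-diallylbiphenyl-2,2'-diol | C=CCc1ccc(O)c(-c2cc(CC=C)cc([C@@H]3C(Br)=C(C)CC[C@H]3C(C)C)c2O)c1
F4 | step 2 | (S)-3-isopropyl-6-methylhepta-1,6-diene | C=C[C@H](C(C)C)CCC(C)=C
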